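**Plan**

- Retrosynthesis: the O–CH2 bonds of two methoxymethyl ethers (on O3 and O7) are cut first, then the C3''–O bond of a (2''R)-2'',3''-epoxide, then both oxirane C–O bonds, which leads back to a 3'-prenyl flavonol.
- Earlier cuts: C3–O (hydroxylation of the flavone C3–H), O1–C2 and the C3–C(=O) acyl bond of ring C (Baker–Venkataraman), the aryl ester, C3'–C1'' (aryl–prenyl), and the C6–O bond of ring A (Elbs).
- Forward order: ring A acetophenone from phloroacetophenone; ring B acid from 3-bromo-4-methoxybenzoic acid and prenyl bromide; ester, then diketone, then ring C; then the C3 oxygen, capping, epoxidation, isomerisation and deprotection.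
- Enabling feature: the chain on C3' of ring B carries OH on C2'' and a C3''=C4'' isopropenyl group, which is what an oxirane across C2''=C3'' of a prenyl group gives when opened towards a methyl group. That alkene is the only isolated, electron-rich C=C once ring C and both hydroxyls are masked.
- Stereochemistry: the single stereocentre C2'' comes from a ketone-catalysed asymmetric epoxidation; its C–O bond is not touched afterwards.

Key step: step 12

Assumption: the D-fructose-derived ketone is taken to deliver oxygen to the alkene face that gives the (2''R)-epoxide, as the spiro transition-state model predicts for trisubstituted alkenes. Locants: chromone numbering for rings A and C, primed for ring B, doubly primed (C1''–C4'') for the side chain.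

**Route**

Step 1
Reactants: 1 2',4',6'-trihydroxyacetophenone
Product: 2 1-[4-(benzyloxy)-2,6-dihydroxyphenyl]ethanone
Conditions: BnBr (1.0 equiv), K2CO3 (1.1 equiv), DMF, 0 °C → rt
Reagents that add atoms: benzyl bromide, BrCc1ccccc1
Why: Williamson etherification; the 4-OH is para to the acetyl group and is the only hydroxyl not hydrogen-bonded to the carbonyl, so it is the most acidic and should be alkylated first when the halide is limiting.

Step 2
Reactants: 2 1-[4-(benzyloxy)-2,6-dihydroxyphenyl]ethanone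
Product: 3 1-[4-(benzyloxy)-2-hydroxy-6-methoxyphenyl]ethanone
Conditions: Me2SO4 (1.05 equiv), K2CO3, acetone, reflux
Reagents that add atoms: dimethyl sulfate, COS(=O)(=O)OC
Why: Williamson O-methylation of one of the two equivalent ortho hydroxyls; the remaining one is then locked in a hydrogen bond to the ketone and should resist a second methylation.

Step 3
Reactants: 3 1-[4-(benzyloxy)-2-hydroxy-6-methoxyphenyl]ethanone
Product: 5 1-[4-(benzyloxy)-3,6-dihydroxy-2-methoxyphenyl]ethanone, via potassium aryl sulfate 4 (not isolated)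
Conditions: K2S2O8, aq. NaOH, pyridine, 15 °C; then aq. HCl, Na2SO3, 90 °C
Reagents that add atoms: potassium peroxydisulfate, [K+].[K+].[O-]S(=O)(=O)OOS(=O)(=O)[O-]
Why: Elbs persulfate oxidation; the phenoxide attacks a peroxide oxygen through its only free para carbon, and brief warm dilute acid hydrolyses the aryl sulfate to the quinol while the benzyl ether should survive.

Step 4
Reactants: 5 1-[4-(benzyloxy)-3,6-dihydroxy-2-methoxyphenyl]ethanone
Product: 6 1-[4-(benzyloxy)-6-hydroxy-2,3-dimethoxyphenyl]ethanone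
Conditions: Me2SO4 (1.05 equiv), K2CO3, acetone, reflux
Reagents that add atoms: dimethyl sulfate, COS(=O)(=O)OC
Why: Selective Williamson methylation; the newly introduced hydroxyl is free whereas the ortho hydroxyl is chelated to the acetyl group, so one equivalent of the alkylating agent should methylate only the former.

Step 5
Reactants: 6 1-[4-(benzyloxy)-6-hydroxy-2,3-dimethoxyphenyl]ethanone
Product: 7 1-(4,6-dihydroxy-2,3-dimethoxyphenyl)ethanone
Conditions: H2 (1 atm), 10% Pd/C, EtOAc–MeOH, rt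
Reagents that add atoms: none
Why: Catalytic hydrogenolysis of the benzyl ether, placed before any alkene is present; the chelated aryl ketone should not be reduced at atmospheric pressure.

Step 6
Reactants: 7 1-(4,6-dihydroxy-2,3-dimethoxyphenyl)ethanone
Product: 8 1-[6-hydroxy-2,3-dimethoxy-4-(methoxymethoxy)phenyl]ethanone
Conditions: MOMCl (1.1 equiv), i-Pr2NEt, CH2Cl2, 0 °C
Reagents that add atoms: chloromethyl methyl ether, COCCl
Why: Selective methoxymethylation (acetal formation) of the non-chelated para hydroxyl with a hindered amine base; the chelated ortho hydroxyl needed for the ester stays free.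

Step 7
Reactants: 9 3-bromo-4-methoxybenzoic acid; 10 prenyl bromide (1-bromo-3-methylbut-2-ene)
Product: 12 4-methoxy-3-(3-methylbut-2-en-1-yl)benzoic acid, via dilithiated benzoate 11 (not isolated)
Conditions: n-BuLi (2.1 equiv), THF, −78 °C; CuBr·SMe2 (10 mol %), 10, −78 → 0 °C; aq. HCl
Reagents that add atoms: none
Why: Bromine–lithium exchange on the lithium carboxylate gives an ortho-methoxy-stabilised aryllithium, and copper-catalysed SN2 allylation with the primary allylic bromide should give the linear prenyl arene; the carboxylate is too poor an electrophile at −78 °C to be attacked.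

Step 8
Reactants: 8 1-[6-hydroxy-2,3-dimethoxy-4-(methoxymethoxy)phenyl]ethanone; 12 4-methoxy-3-(3-methylbut-2-en-1-yl)benzoic acid
Product: 13 2-acetyl-3,4-dimethoxy-5-(methoxymethoxy)phenyl 4-methoxy-3-(3-methylbut-2-en-1-yl)benzoate
Conditions: EDC·HCl, DMAP, CH2Cl2, rt
Reagents that add atoms: none
Why: Steglich esterification; carbodiimide activation with DMAP acylates the chelated phenol without generating HCl, which could add to the prenyl alkene or cleave the acetal.

Step 9
Reactants: 13 2-acetyl-3,4-dimethoxy-5-(methoxymethoxy)phenyl 4-methoxy-3-(3-methylbut-2-en-1-yl)benzoate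
Product: 15 5,6-dimethoxy-2-[4-methoxy-3-(3-methylbut-2-en-1-yl)phenyl]-7-(methoxymethoxy)-4H-chromen-4-one, via 1,3-diketone 14 (not isolated)
Conditions: LiN(SiMe3)2 (3 equiv), THF, −78 → 0 °C; then AcOH, NaOAc, 95 °C
Reagents that add atoms: none
Why: Baker–Venkataraman rearrangement (O-to-C acyl transfer from the ketone enolate) followed by acetate-buffered cyclodehydration of the 2-hydroxyaryl 1,3-diketone closes ring C under conditions mild enough to spare the acetal and the trisubstituted alkene.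

Step 10
Reactants: 15 5,6-dimethoxy-2-[4-methoxy-3-(3-methylbut-2-en-1-yl)phenyl]-7-(methoxymethoxy)-4H-chromen-4-one
Product: 18 3-hydroxy-5,6-dimethoxy-2-[4-methoxy-3-(3-methylbut-2-en-1-yl)phenyl]-7-(methoxymethoxy)-4H-chromen-4-one, via 3-lithioflavone 16 (not isolated), via 3-boronate ester 17 (not isolated)
Conditions: LiN(i-Pr)2, THF, −78 °C; B(OMe)3, −78 → 0 °C; AcOH, 30% H2O2, 0 °C
Reagents that add atoms: hydrogen peroxide, OO
Why: C3-lithiation of the flavone (the only C–H alpha to the C4 carbonyl), borate trapping and boronate oxidation (1,2-shift from boron to oxygen) install the 3-hydroxyl without an electrophilic oxidant that would attack the prenyl alkene.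

Step 11
Reactants: 18 3-hydroxy-5,6-dimethoxy-2-[4-methoxy-3-(3-methylbut-2-en-1-yl)phenyl]-7-(methoxymethoxy)-4H-chromen-4-one
Product: 19 5,6-dimethoxy-2-[4-methoxy-3-(3-methylbut-2-en-1-yl)phenyl]-3,7-bis(methoxymethoxy)-4H-chromen-4-one
Conditions: MOMCl, i-Pr2NEt, DMAP (cat.), CH2Cl2, 0 °C → rt
Reagents that add atoms: chloromethyl methyl ether, COCCl
Why: O-alkylation of the enolic 3-hydroxyl with the α-chloro ether (methoxymethylation) caps the last free O–H before the oxidation.

Step 12
Reactants: 19 5,6-dimethoxy-2-[4-methoxy-3-(3-methylbut-2-en-1-yl)phenyl]-3,7-bis(methoxymethoxy)-4H-chromen-4-one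
Product: 20 2-(3-{[(2R)-3,3-dimethyloxiran-2-yl]methyl}-4-methoxyphenyl)-5,6-dimethoxy-3,7-bis(methoxymethoxy)-4H-chromen-4-one
Conditions: 1,2:4,5-di-O-isopropylidene-β-D-erythro-hexo-2,3-diulo-2,6-pyranose (30 mol %), KHSO5 (as 2KHSO5·KHSO4·K2SO4), K2CO3, Bu4NHSO4, MeCN–CH2(OMe)2–aq. Na2B4O7 buffer (pH 10.5), 0 °C
Reagents that add atoms: potassium peroxymonosulfate, [K+].[O-]S(=O)(=O)OO
Why: KHSO5 converts the chiral ketone into a dioxirane, which passes one oxygen atom to the C2''=C3'' alkene through a concerted spiro transition state and regenerates the ketone; the closest known reaction type is the Shi asymmetric epoxidation of trisubstituted alkenes. The oxirane closes by simultaneous formation of both C–O bonds, a [2+1] oxygen-atom addition, so no separate ring-closure mode is involved. C2'' is set by the catalyst: in the favoured spiro arrangement the alkene approaches the dioxirane face remote from the fused dioxolane, and the D-fructose-derived ketone is expected to give the (2''R)-epoxide. The step needs site selectivity, which the substrate secures because the prenyl C=C is its only isolated, electron-rich alkene: C2=C3 of ring C is a tetrasubstituted vinylogous ester deactivated by the C4 carbonyl, and both hydroxyls are capped so that no phenoxide or enol meets the oxidant. Buffering at pH 10.5 and 0 °C suppresses Baeyer–Villiger loss of the catalyst and should leave the acetals untouched.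

Step 13
Reactants: 20 2-(3-{[(2R)-3,3-dimethyloxiran-2-yl]methyl}-4-methoxyphenyl)-5,6-dimethoxy-3,7-bis(methoxymethoxy)-4H-chromen-4-one
Product: 21 2-{3-[(2R)-2-hydroxy-3-methylbut-3-en-1-yl]-4-methoxyphenyl}-5,6-dimethoxy-3,7-bis(methoxymethoxy)-4H-chromen-4-one
Conditions: Et2AlCl, lithium 2,2,6,6-tetramethylpiperidide (4 equiv each), toluene, 0 °C; aq. potassium sodium tartrate
Reagents that add atoms: none
Why: Aluminium-amide-promoted isomerisation of a trisubstituted epoxide to an allylic alcohol; aluminium binds the oxirane oxygen and the amide removes a proton from a C3'' methyl group in a syn elimination that breaks only the C3''–O bond, so the C2''–O bond and the (R) configuration are retained.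

Step 14
Reactants: 21 2-{3-[(2R)-2-hydroxy-3-methylbut-3-en-1-yl]-4-methoxyphenyl}-5,6-dimethoxy-3,7-bis(methoxymethoxy)-4H-chromen-4-one
Product: 22 3,7-dihydroxy-2-{3-[(2R)-2-hydroxy-3-methylbut-3-en-1-yl]-4-methoxyphenyl}-5,6-dimethoxy-4H-chromen-4-one
Conditions: 2 M aq. HCl, MeOH, 40 °C
Reagents that add atoms: none
Why: Acid-catalysed acetal cleavage (transacetalisation to methanol) removes both methoxymethyl groups; the secondary allylic alcohol, whose ionisation would give only a poorly stabilised cation, and the aryl methyl ethers should survive dilute acid at this temperature.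

**Compound list**

1 | 2',4',6'-trihydroxyacetophenone | CC(=O)c1c(O)cc(O)cc1O | starting material
2 | 1-[4-(benzyloxy)-2,6-dihydroxyphenyl]ethanone | CC(=O)c1c(O)cc(OCc2ccccc2)cc1O | intermediate
3 | 1-[4-(benzyloxy)-2-hydroxy-6-methoxyphenyl]ethanone | CC(=O)c1c(O)cc(OCc2ccccc2)cc1OC | intermediate
4 | potassium 3-acetyl-6-(benzyloxy)-4-hydroxy-2-methoxyphenyl sulfate | CC(=O)c1c(O)cc(OCc2ccccc2)c(OS(=O)(=O)[O-])c1OC.[K+] | intermediate
5 | 1-[4-(benzyloxy)-3,6-dihydroxy-2-methoxyphenyl]ethanone | CC(=O)c1c(O)cc(OCc2ccccc2)c(O)c1OC | intermediate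
6 | 1-[4-(benzyloxy)-6-hydroxy-2,3-dimethoxyphenyl]ethanone | CC(=O)c1c(O)cc(OCc2ccccc2)c(OC)c1OC | intermediate
7 | 1-(4,6-dihydroxy-2,3-dimethoxyphenyl)ethanone | CC(=O)c1c(O)cc(O)c(OC)c1OC | intermediate
8 | 1-[6-hydroxy-2,3-dimethoxy-4-(methoxymethoxy)phenyl]ethanone | CC(=O)c1c(O)cc(OCOC)c(OC)c1OC | intermediate
9 | 3-bromo-4-methoxybenzoic acid | COc1ccc(C(=O)O)cc1Br | starting material
10 | prenyl bromide (1-bromo-3-methylbut-2-ene) | CC(C)=CCBr | starting material
11 | lithium 3-lithio-4-methoxybenzoate | [Li]c1cc(C(=O)[O-])ccc1OC.[Li+] | intermediate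
12 | 4-methoxy-3-(3-methylbut-2-en-1-yl)benzoic acid | COc1ccc(C(=O)O)cc1CC=C(C)C | intermediate
13 | 2-acetyl-3,4-dimethoxy-5-(methoxymethoxy)phenyl 4-methoxy-3-(3-methylbut-2-en-1-yl)benzoate | CC(=O)c1c(OC(=O)c2ccc(OC)c(CC=C(C)C)c2)cc(OCOC)c(OC)c1OC | intermediate
14 | 1-[6-hydroxy-2,3-dimethoxy-4-(methoxymethoxy)phenyl]-3-[4-methoxy-3-(3-methylbut-2-en-1-yl)phenyl]propane-1,3-dione | O=C(CC(=O)c1ccc(OC)c(CC=C(C)C)c1)c1c(O)cc(OCOC)c(OC)c1OC | intermediate
15 | 5,6-dimethoxy-2-[4-methoxy-3-(3-methylbut-2-en-1-yl)phenyl]-7-(methoxymethoxy)-4H-chromen-4-one | CC(C)=CCc1cc(-c2cc(=O)c3c(OC)c(OC)c(OCOC)cc3o2)ccc1OC | intermediate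
16 | 3-lithio-5,6-dimethoxy-2-[4-methoxy-3-(3-methylbut-2-en-1-yl)phenyl]-7-(methoxymethoxy)-4H-chromen-4-one | [Li]c1c(-c2ccc(OC)c(CC=C(C)C)c2)oc2cc(OCOC)c(OC)c(OC)c2c1=O | intermediate
17 | dimethyl {5,6-dimethoxy-2-[4-methoxy-3-(3-methylbut-2-en-1-yl)phenyl]-7-(methoxymethoxy)-4-oxo-4H-chromen-3-yl}boronate | COB(OC)c1c(-c2ccc(OC)c(CC=C(C)C)c2)oc2cc(OCOC)c(OC)c(OC)c2c1=O | intermediate
18 | 3-hydroxy-5,6-dimethoxy-2-[4-methoxy-3-(3-methylbut-2-en-1-yl)phenyl]-7-(methoxymethoxy)-4H-chromen-4-one | CC(C)=CCc1cc(-c2oc3cc(OCOC)c(OC)c(OC)c3c(=O)c2O)ccc1OC | intermediate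
19 | 5,6-dimethoxy-2-[4-methoxy-3-(3-methylbut-2-en-1-yl)phenyl]-3,7-bis(methoxymethoxy)-4H-chromen-4-one | CC(C)=CCc1cc(-c2oc3cc(OCOC)c(OC)c(OC)c3c(=O)c2OCOC)ccc1OC | intermediate
20 | 2-(3-{[(2R)-3,3-dimethyloxiran-2-yl]methyl}-4-methoxyphenyl)-5,6-dimethoxy-3,7-bis(methoxymethoxy)-4H-chromen-4-one | CC4(C)[C@H](O4)Cc1cc(-c2oc3cc(OCOC)c(OC)c(OC)c3c(=O)c2OCOC)ccc1OC | intermediate
21 | 2-{3-[(2R)-2-hydroxy-3-methylbut-3-en-1-yl]-4-methoxyphenyl}-5,6-dimethoxy-3,7-bis(methoxymethoxy)-4H-chromen-4-one | C=C(C)[C@H](O)Cc1cc(-c2oc3cc(OCOC)c(OC)c(OC)c3c(=O)c2OCOC)ccc1OC | intermediate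
22 | 3,7-dihydroxy-2-{3-[(2R)-2-hydroxy-3-methylbut-3-en-1-yl]-4-methoxyphenyl}-5,6-dimethoxy-4H-chromen-4-one | C=C(C)[C@H](O)Cc1cc(-c2oc3cc(O)c(OC)c(OC)c3c(=O)c2O)ccc1OC | target

**Summary**

Total step count: 14.
Longest linear sequence: 13 steps (steps 1–6, then 8–14); step 7 is the convergent branch.

**Steps most likely to fail**

1. Step 10. The C3 anion may open ring C by retro-oxa-Michael cleavage, the amide base may instead metalate C8 next to the acetal, or the boronate oxidation may stall. The fallback sets out from acetophenone 8 and acid 9 and rejoins at 19; it brings in the C3 oxygen by dioxirane oxidation before any prenyl group is present and attaches the prenyl group last.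
   - Acetophenone 8 is esterified with acid 9 (EDC·HCl, DMAP) to 2-acetyl-3,4-dimethoxy-5-(methoxymethoxy)phenyl 3-bromo-4-methoxybenzoate F1.
   - LiN(SiMe3)2 rearranges this to 1-(3-bromo-4-methoxyphenyl)-3-[6-hydroxy-2,3-dimethoxy-4-(methoxymethoxy)phenyl]propane-1,3-dione F2.
   - NaOAc in AcOH closes it to 2-(3-bromo-4-methoxyphenyl)-5,6-dimethoxy-7-(methoxymethoxy)-4H-chromen-4-one F3.
   - Dimethyldioxirane in acetone should epoxidise C2=C3 to racemic 2-(3-bromo-4-methoxyphenyl)-2,3-epoxy-5,6-dimethoxy-7-(methoxymethoxy)-2,3-dihydro-4H-chromen-4-one F4.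
   - On silica gel this should open to 2-(3-bromo-4-methoxyphenyl)-3-hydroxy-5,6-dimethoxy-7-(methoxymethoxy)-4H-chromen-4-one F5.
   - MOMCl and i-Pr2NEt give 2-(3-bromo-4-methoxyphenyl)-5,6-dimethoxy-3,7-bis(methoxymethoxy)-4H-chromen-4-one F6.
   - Stille coupling with tributyl(3-methylbut-2-en-1-yl)stannane and Pd(PPh3)4 in DMF at 90 °C should deliver 19.

2. Step 13. Lewis-acid-triggered hydride shift of the oxirane to a ketone (Meinwald rearrangement), sequestration of the aluminium amide by the carbonyl and acetal oxygens, or attack on ring C may compete with the methyl deprotonation. The fallback sets out from epoxide 20 and rejoins at 21; it replaces the elimination by hydrolytic opening and dehydration.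
   - Brief treatment with catalytic aq. HClO4 in THF at 0 °C should open the oxirane at the tertiary C3'' (C2'' untouched) to 2-{3-[(2R)-2,3-dihydroxy-3-methylbutyl]-4-methoxyphenyl}-5,6-dimethoxy-3,7-bis(methoxymethoxy)-4H-chromen-4-one F7.
   - Ac2O in pyridine acylates only the secondary hydroxyl to (2R)-1-{5-[5,6-dimethoxy-3,7-bis(methoxymethoxy)-4-oxo-4H-chromen-2-yl]-2-methoxyphenyl}-3-hydroxy-3-methylbutan-2-yl acetate F8.
   - SOCl2 in pyridine at 0 °C dehydrates the tertiary alcohol away from the acetoxy carbon to (2R)-1-{5-[5,6-dimethoxy-3,7-bis(methoxymethoxy)-4-oxo-4H-chromen-2-yl]-2-methoxyphenyl}-3-methylbut-3-en-2-yl acetate F9.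
   - K2CO3 in MeOH removes the acetate to give 21.

3. Step 3. The persulfate oxidation may stop at low conversion because the benzyl ether dissolves poorly in aqueous alkali, and over-oxidation to dark polymeric material may consume the product. The fallback sets out from phenol 3 and rejoins at quinol 5; it goes through the quinone oxidation level.
   - Teuber oxidation with K2[ON(SO3)2] in KH2PO4-buffered aqueous acetone should give 2-acetyl-5-(benzyloxy)-3-methoxycyclohexa-2,5-diene-1,4-dione F10.
   - Na2S2O4 in a two-phase EtOAc–water mixture reduces the quinone to 5.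

**Further compounds**

F1 | step 10 | 2-acetyl-3,4-dimethoxy-5-(methoxymethoxy)phenyl 3-bromo-4-methoxybenzoate | CC(=O)c1c(OC(=O)c2ccc(OC)c(Br)c2)cc(OCOC)c(OC)c1OC
F2 | step 10 | 1-(3-bromo-4-methoxyphenyl)-3-[6-hydroxy-2,3-dimethoxy-4-(methoxymethoxy)phenyl]propane-1,3-dione | O=C(CC(=O)c1ccc(OC)c(Br)c1)c1c(O)cc(OCOC)c(OC)c1OC
F3 | step 10 | 2-(3-bromo-4-methoxyphenyl)-5,6-dimethoxy-7-(methoxymethoxy)-4H-chromen-4-one | COc1ccc(-c2cc(=O)c3c(OC)c(OC)c(OCOC)cc3o2)cc1Br
F4 | step 10 | 2-(3-bromo-4-methoxyphenyl)-2,3-epoxy-5,6-dimethoxy-7-(methoxymethoxy)-2,3-dihydro-4H-chromen-4-one (racemic) | COc1ccc(C23OC2C(=O)c2c(OC)c(OC)c(OCOC)cc2O3)cc1Br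
F5 | step 10 | 2-(3-bromo-4-methoxyphenyl)-3-hydroxy-5,6-dimethoxy-7-(methoxymethoxy)-4H-chromen-4-one | COc1ccc(-c2oc3cc(OCOC)c(OC)c(OC)c3c(=O)c2O)cc1Br
F6 | step 10 | 2-(3-bromo-4-methoxyphenyl)-5,6-dimethoxy-3,7-bis(methoxymethoxy)-4H-chromen-4-one | COc1ccc(-c2oc3cc(OCOC)c(OC)c(OC)c3c(=O)c2OCOC)cc1Br
F7 | step 13 | 2-{3-[(2R)-2,3-dihydroxy-3-methylbutyl]-4-methoxyphenyl}-5,6-dimethoxy-3,7-bis(methoxymethoxy)-4H-chromen-4-one | CC(C)(O)[C@H](O)Cc1cc(-c2oc3cc(OCOC)c(OC)c(OC)c3c(=O)c2OCOC)ccc1OC
F8 | step 13 | (2R)-1-{5-[5,6-dimethoxy-3,7-bis(methoxymethoxy)-4-oxo-4H-chromen-2-yl]-2-methoxyphenyl}-3-hydroxy-3-methylbutan-2-yl acetate | CC(C)(O)[C@H](OC(C)=O)Cc1cc(-c2oc3cc(OCOC)c(OC)c(OC)c3c(=O)c2OCOC)ccc1OC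
F9 | step 13 | (2R)-1-{5-[5,6-dimethoxy-3,7-bis(methoxymethoxy)-4-oxo-4H-chromen-2-yl]-2-methoxyphenyl}-3-methylbut-3-en-2-yl acetate | C=C(C)[C@H](OC(C)=O)Cc1cc(-c2oc3cc(OCOC)c(OC)c(OC)c3c(=O)c2OCOC)ccc1OC
F10 | step 3 | 2-acetyl-5-(benzyloxy)-3-methoxycyclohexa-2,5-diene-1,4-dione | CC(=O)C1=C(OC)C(=O)C(OCc2ccccc2)=CC1=O
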